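How much target and side product stand in this flask at the end of the run, and is it still moving?

substrate 0.10 M; reagent 0.950 equiv; transfer agent 0.100 M; initiator 5 mol%; time 3.0 h

    2 second chain carrier → ended chains B (k1 = 9.9 × 10⁷ M⁻¹ s⁻¹)
    substrate + initiating radical → capped initiator + first chain carrier (k2 = 6.2 × 10⁵ M⁻¹ s⁻¹)
    substrate + second chain carrier → by-product + first chain carrier (k3 = 33000 M⁻¹ s⁻¹)
    2 first chain carrier → ended chains A (k4 = 1.4 × 10⁷ M⁻¹ s⁻¹)
    initiator → 2 initiating radical (k5 = 3.9 × 10⁻⁴ s⁻¹)
    transfer agent + first chain carrier → side product + idle radical (k6 = 1.0 × 10⁵ M⁻¹ s⁻¹)
    reagent + first chain carrier → target + second chain carrier (k7 = 1.3 × 10⁶ M⁻¹ s⁻¹)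
    2 idle radical → ended radicals (k8 = 5 × 10⁸ M⁻¹ s⁻¹)

- the state of affairs at 3.0 h: stopped, and by what, or still going (all of the substrate has reacted / it is still moving / the reagent has run out first)
- amount of target at 3.0 h, in percent of the substrate charged
- amount of side product at 3.0 h, in percent of the substrate charged

- percentages count the substrate that a species holds: one ended chains A counts as two
- for a step with 2 of a species take k times the square, and two of it per event
- the reaction counts as stopped when no species that holds the substrate changes by six tenths of a point or more over the second half of the time
- run time (flask): 3.0 h

*What does the first chain carrier choose between?* Reagent and transfer agent. Each falls in proportion to its own amount times the same carrier, so in this flask the fraction of reagent left equals the fraction of transfer agent left raised to a fixed power. That power is the selectivity factor, the constant of the reagent step over that of the transfer step: 13.0.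

*How much transfer agent goes?* It is the small term, so I reckon just its loss. Take it that each radical ends on the transfer agent as one side product. Each initiator gives two radicals, so by 3.0 h the side product is 9.85 %, and 90.1 % of the transfer agent remains.

*And the reagent?* The power leaves 26.0 % of it, so a loss of 9.90 % of the transfer agent takes 74.0 % of the reagent. Target is the reagent charge times that loss: 70.3 %.

*Is it over?* Over the second half of the time, target still gains 4.1 percentage points, beyond the margin in the notes, so I say it is still moving.

*Where is the weak spot?* The second chain carrier ends in pairs. Balancing the carriers at the start, with radicals made by the initiator and removed by the transfer agent, that ending takes 1.08 % of the radicals, hardly any.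

The forecast says it is still moving, with 70 % target and 9.8 % side product, reasoning that “Reagent and transfer agent compete for the same carrier”. That is my route too, so our agreement checks nothing.

In the simulation it is still moving, with 70.1 % target, 9.79 % side product and 26 % of the reagent left.

The selectivity factor of 13.0 carries over to the neighbouring flask charged with 0.17 M of transfer agent. The same radicals are now a smaller fraction of that charge, so 94.2 % of its transfer agent should remain. That leaves 46.0 % of its reagent and gives 51.3 % target. The simulated neighbour holds 94.2 % transfer agent, 46.1 % reagent and 51.2 % target, with side product at 9.83 %.

The rate constants are invented; no experiment stands behind them.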